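Take the late readings first: that was the chair's direction at the meeting on this flask, in which incoming ligand exchanges onto the starting complex in a closed, stirred, isothermal vessel.

all flasks: starting complex 0.19 M
- zeta: incoming ligand 3 equiv; the very flask that is asked about, followed so far
- flask: incoming ligand 3.00 equiv; time 40 h

zeta run (percent of the starting complex charged)

| time / h | complex with one exchanged / % | complex with two exchanged / % | starting complex / % |
|---|---|---|---|
| 1.33 | 55 | 10 | 31 |
| 4.00 | 49 | 23 | 12 |
| 8.00 | 37 | 19 | 2 |
| 12.0 | 34 | 20 | 4 |
| 15.0 | 33 | 18 | 2 |

(scatter of a reading: 2 percentage points)

- equivalents of incoming ligand to starting complex, everything else as given, that leave most complex with one exchanged at 40 h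
- the amount of complex with one exchanged then, in percent of the starting complex charged
- the amount of complex with one exchanged with the amounts as given



The chair noted that the zeta run is this same flask, followed so far to 15.0 h. The species read add up to 96.0% at 1.33 h but 53.0% at 15.0 h, so the rest of the complex stands in something unread.

The first chemist argued for freezing what hardly moves late in the run. Summed over the readings from 8.00 h to 15.0 h, c(complex with one exchanged) and c(complex with two exchanged) stand at 1.82 to one. She named this the frozen ratio, the late c(complex with one exchanged) per c(complex with two exchanged), and said it is a reading and carries the scatter of the readings. Multiplying it by the last c(complex with two exchanged), 18%, she committed to 32.8% for n, as her own figure.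

The forecaster, expecting “one-exchanged to drift only slightly”, put n lower, at 30% (23% to 34%). He gave the best charge as 1.2 equiv (1 equiv to 1.7 equiv), yielding 55% (43% to 63%).

The flask gives 29.7% for n, below her 32.8%, and 54.7% at 1.35 equiv.

    starting complex + incoming ligand → leaving ligand + complex with one exchanged (k = 5.10 × 10⁻⁴ /M/s)
    complex with one exchanged + incoming ligand → leaving ligand + complex with two exchanged (k = 2.00 × 10⁻⁴ /M/s)
    complex with two exchanged + incoming ligand → leaving ligand + complex with three exchanged (k = 3.70 × 10⁻⁴ /M/s)
    complex with three exchanged + incoming ligand → leaving ligand + complex with four exchanged (k = 2.80 × 10⁻⁴ /M/s)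
    complex with two exchanged ⇌ isomer of the product (K = 0.530, k = 9.20 × 10⁻⁶ /s)
    incoming ligand → decomposed reagent (k = 1.50 × 10⁻⁵ /s)

While incoming ligand, the limiting reagent here, fell to 33.9% of its charge at 4.00 h, the exchange steps and the decomposition to decomposed reagent ran side by side, and at 20.0 h, with 1.41% left, the decomposition had 98% of its turnover behind it. At 40.0 h in this flask, the frozen ratio of 1.82 times c(complex with two exchanged) of 15.8% gives 28.8%, and in the neighbour charged with 0.47 M of starting complex, the same ratio times 13.0% gives 23.7% against the 22.2% found.

Readings and results come from a simulation from invented constants; noise was put on by code.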